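Beside this flask stands a neighbour charged with 0.021 M of free catalyst; keep it in mind, and reckon the thinner recipe first.

substrate 0.56 M; gas phase 38 mM (held); free catalyst 5.3 mM; impurity 5.7 mM; time 20 min

    gas phase ⇌ dissolved gas, rate k1*(csat - [dissolved gas]) (k1 = 0.016 s⁻¹, csat = 38 mM)
    dissolved gas + free catalyst → spent catalyst B (k2 = 0.063 M⁻¹ s⁻¹)
    substrate + dissolved gas + free catalyst ⇌ free catalyst + target (K3 = 9.2 M⁻¹, k3 = 16 M⁻² s⁻¹)
    free catalyst + impurity → spent catalyst A (k4 = 9.5 M⁻¹ s⁻¹)

- delta: doubling the transfer coefficient of step 1, all else as stated
- alpha: doubling the saturation concentration of gas phase, all else as stated
- theta: doubling the amount of free catalyst, all else as stated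

- how much target there is at 20 min, in percent of the substrate charged
- the change that raises the amount of target at 20 min, in percent of the substrate charged most ("none" if none brings more than 2 percentage points) (delta / alpha / theta / none)
- amount of target at 20 min, in percent of the substrate charged, after alpha

- at the start none of the gas is dissolved
- run time (flask): 20 min

Begin with step 4. It removes impurity at the relative rate k4 times c(free catalyst), so the logarithm of the impurity's fall measures the area under the free-catalyst curve. In this flask the charge of free catalyst is the smaller side of step 4, with 5.3 mM against 5.7 mM of impurity. Step 2 takes catalyst far more slowly than step 4 does at the start, so let the impurity end at 0.400 mM. Dividing the area by the catalyst charge gives 0.879 min of working time: the time the charged catalyst, undiminished, would need to do the turnover it really does.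

Now reach the target by two ways. From the catalyst side, put dissolved gas at saturation throughout, and step 3 forward makes 17.0% of the substrate charged in the working time. From the gas side, step 1 delivers 5.73% into an empty solution in that time. The two part, and the first cheats: filling takes 1.04 min, longer than the working time, while the forward rate of step 3, at the concentrations as charged, gives dissolved gas a half-life of 0.24 min. Commit to the second figure for y, and to 11.5% after alpha. After theta the catalyst charge exceeds the impurity, so step 4 can take no more than 5.7 mM of it and 4.90 mM stays out of step 4's reach; expect theta to win.

The forecast gives 4.7% for y, lower than my figure, on the ground that the impurity “kills it within a few minutes, before much gas has dissolved”. It names theta as the best change, and it puts alpha at 7%, less than double its y, on a second ground: the extra dissolved gas also speeds catalyst loss through step 2, and the reverse of step 3 takes back some target.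

The flask gives 5.05%, and 8.29% after alpha, under my doubled figure; theta gains 19 percentage points, alpha 3.2 points, delta 1.2 points. The impurity left, 11%, puts the working time at 0.729 min. The neighbour flask ends with 0% of its impurity, 8.71% of its catalyst free, and 25.0% target. This flask has 0.128% of its catalyst free at 10.0 min, and target stands at 5.01% then, 5.05% at 40.0 min, and 5.05% at 200 min.

Its constants are invented, and the outcome is calculated.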